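The rate constants are made up; the result is computed.

In a one-step world each molecule of the charge has one road and its yield is no question; this flask has a side road, and we reckon the leak through it as a small correction to the straight chain.

    starting material → intermediate A (k1 = 0.053 s⁻¹)
    intermediate A → intermediate B (k2 = 0.13 s⁻¹)
    intermediate B → product (k3 = 0.18 s⁻¹)
    starting material + protic impurity → quenched substrate (k4 = 0.026 M⁻¹ s⁻¹)

starting material 1.0 M; protic impurity 0.300 M; time 20 min

- the reaction counts as stopped when no species that holds the starting material changes by six tenths of a point or more over the second half of the time
- run time (flask): 20 min

* which holds at 20 min: what has brought the reaction to rest, or that it has not come to rest (all of the starting material has reacted / forward and back rates have come level / it is still moving)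
* part of the starting material gone at 20 min
* the product standing at 20 min, as a percentage of the starting material charged
* amount of product if the flask were left three thousand times as long, in percent of the starting material charged

Does the chain finish in time? The step from starting material to intermediate A is slower than the two later steps, its half-life is 0.218 min, and the time given holds 91.8 of those half-lives, so we expect all of the starting material has reacted, with 100% gone. Since no step runs back, the product is then the charge minus what the quench took.

How large is that leak? With H the concentration of protic impurity, a molecule of starting material is quenched against going forward at odds sH, where s, the quench rate constant over the forward one, is 0.491 M⁻¹, a selectivity factor per unit of impurity. At the charge these odds are 0.147, so with H held fixed (pseudo-first-order) the loss is the charge times sH/(1+sH), or 0.128 M.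

May H be held? That loss is 42.8% of the impurity charge, so we repeat the reckoning with H at the midpoint of its fall, which gives 0.104 M lost, hence 89.6% of product, and 89.6% for the long wait.

The forecast: all of the starting material has reacted, 100% gone, 89.4% of product at 20 min and 89.4% in the long wait, on the ground that “nothing is reversible, so the product figure is already final”. Beside its product figure stands our own 89.6%.

The simulation gives: all of the starting material has reacted, 100% gone, 89.4% of product at 20 min and 89.4% in the long wait. In this flask the product reads 89.1% after 2.00 min and 89.4% at 200 min.

The forecast's product figure for this flask does not carry over to the neighbour flask charged with 1.2 M of protic impurity, where sH starts at 0.589. The first pass there loses 0.371 M, and the midpoint pass loses 0.332 M, which leaves 66.8% of product. The neighbour flask shows 66.6% of product, with 33.4% as quenched substrate and 72% of its protic impurity left.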